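## The problem

The target, 6β-acetoxy-5α-labda-8,13Z-diene-7α,15-diol (5S,6S,7S,10S), is a trans-fused decalin. Ring A (C1–C5, C10) carries a gem-dimethyl group at C4. Ring B (C5–C10) carries the angular methyl at C10, a tetrasubstituted C8=C9 double bond with a methyl on C8, and on C9 a six-carbon chain ending in a Z-trisubstituted allylic alcohol (C13=C14, C15–OH). The four stereocentres are contiguous in ring B: quaternary C10, C5 (H trans to the C10 methyl), C6 (acetoxy on the β face, syn-axial to the C10 methyl and the β methyl on C4) and C7 (allylic hydroxyl on the α face). The two oxygens are therefore trans-diaxial. C10 has no hydrogen and cannot be corrected later, but once in place it can control the rest. C5 can relax to the trans fusion through an enol, a hydride can reach a C6 carbonyl only from the α face because two axial methyls close the β face, and the resulting 6β-hydroxyl can deliver a hydride to a C7 carbonyl on its own face. C10 does not control a C7 carbonyl in a flat ring B, where it lies four atoms away. The sensitive points are the C7 carbinol (allylic to a tetrasubstituted alkene, easily ionised), the Z allylic alcohol of the chain, α-ketol shifts between C6 and C7, and the fact that the acetate sits on the least reactive of three hydroxyls. The feature that opens the route is that every carbon of ring B is substituted, with the C7 oxygen para to C10 and the C6 oxygen next to it. Ring B is thus a hexasubstituted guaiacol-type phenol in disguise, and C-alkylation of that phenol at C10 by the C1–C3 unit hanging from C4 closes ring A, creates C10 and leaves the C8=C9 alkene, the C7 carbonyl and a C6 enol ether.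

## Retrosynthesis

**Acetate and silyl groups (32 ⇐ 31 ⇐ 30 ⇐ 29).** The cuts are the acyl C–O bond at O6 and the two O–Si bonds. The 6β-hydroxyl cannot be acylated selectively in a free diol, so the target 32 is traced to the bis-silyl ether 31, in which the acetate was put on the only free hydroxyl of 30. Compound 30 comes from the trans-diol 29 by silylation of the more accessible C7 hydroxyl. Acetylating earlier, at the ketol stage, was rejected as the main line because the C7 carbonyl would then be reduced without the directing hydroxyl and from the wrong face.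

**C7, C6 and C5 (29 ⇐ 28 ⇐ 27 ⇐ 25).** The C7–H bond of 29 is cut back to the α-hydroxy enone 28, where the 6β-hydroxyl delivers the hydride. Ketol 28 is traced to the diol 27 (both C7 epimers) by allylic oxidation, and 27 to the diosphenol 25 by two hydride additions and one protonation at C5. C7 is deliberately left uncontrolled in the first reduction, because the flat dienone offers no bias, and is erased and re-set once C6 exists. C6 and C5 are set by the substrate.

**Enol ether and ring-A alkene (25 ⇐ 24 ⇐ 23).** The O6–CH2 acetal bond and the two C–H bonds at C2 and C3 are cut. The methoxymethyl ether is preferred over a methyl ether because an α-methoxy dienone would need strong acid or hot thiolate for cleavage. Saturation of C2=C3 is placed directly after the ring closure, where the only competing alkene is trisubstituted.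

**Key disconnection (23 ⇐ 22).** The C1–C10 bond is cut, which opens ring A and rearomatises ring B to the phenol 22 with a Z allylic carbonate on the benzylic quaternary carbon C4. Cutting C9–C10 or C5–C10 instead would leave a quaternary centre to be made between two fully substituted carbons by an intermolecular reaction. The chosen cut makes it intramolecularly on a flat precursor whose six substituents can be placed by arene chemistry. The forward reaction must deliver para C-attack, the far allyl terminus and one face of the phenoxide.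

**Tether end groups (22 ⇐ 21 ⇐ 20 ⇐ 19).** The phenol is unmasked last from its silyl ether 21, the carbonate of 21 comes from the allylic alcohol 20, and 20 from the Z enoate 19. The enoate serves as the protected form of the allylic alcohol so that the carbonate appears only after all other palladium-catalysed steps.

**Side chain (19 ⇐ 17 + 4; 17 ⇐ 16; 4 ⇐ 3 ⇐ 1).** The C12–C13 bond is cut between an alkylborane from styrene 17 and the Z vinyl iodide 4, so the alkene geometry is bought with 4 and only transferred. The C9–C11 bond is cut back to the aryl bromide 16. Fragment 4 comes from the iodoalkenol 3 and but-2-yn-1-ol 1. Coupling an alkyl metal directly at the hindered bromide would need a longer fragment synthesis.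

**Z tether alkene (16 ⇐ 15 ⇐ 13).** The C2=C3 bond is cut to the neopentyl aldehyde 15, and the aldehyde to the vinyl group of 13. A Z-selective olefination of an α-quaternary aldehyde is more reliable than forming this alkene while making the quaternary carbon.

**C7 oxygen (13 ⇐ 12 ⇐ 10 ⇐ 9 ⇐ 8).** The C7–O bond is traced through the phenol 12 to the aldehyde 10 (aryl migration), and the C7–CHO bond of 9 to the phenol 8, whose one free ortho position takes the formyl group. Each oxygen gets its own protecting group when it appears, which avoids differentiating a catechol.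

**Quaternary benzylic carbon (8 ⇐ 7 ⇐ 5 + 6).** The C4–C5 bond is cut by a [3,3] shift back to the prenyl ether 7, made from the symmetrical 4-bromo-3,5-dimethylphenol 5 and prenyl bromide 6. The starting phenol already carries both methyls and the C9 halogen, and its two ortho positions become C5 and C7. An intermolecular tert-alkylation at a position flanked by two substituents was judged unreliable.

## Roads not taken

**Alternative 1:** The cuts are C9–C10 and C5–C6 around a ring-A cyclohexanone. In the forward sense the vinylalane A3 adds to the enone A2 under a chiral N-heterocyclic carbene–copper catalyst, and the aluminium enolate is trapped by the aldehyde A4 to give A1 with C10 and C5 set.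
- Merits: enantioselective conjugate addition of alkenylaluminium reagents to β-substituted cyclic enones is established chemistry for all-carbon quaternary centres, and three simple components reach A1 in one operation. In precedent for the key step this road is better than the chosen plan.
- Weak points: A1 still has a ketone at C4 that must become a gem-dimethyl group next to the epimerisable C5 and a retro-aldol-prone carbinol. The C8=C9 bond must be closed by metathesis of two 1,1-disubstituted alkenes to a tetrasubstituted one. C7 carries no oxygen, the side chain must be grown from C12 with Z control, A4 isomerises easily into conjugation, and the C6 configuration from the aldol is uncertain.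
- Comparison: the chosen plan offsets its weaker precedent by delivering, in 23, all twenty skeletal carbons and both ring-B oxygens at the right carbons, so that only redox and protecting-group steps follow.

**Alternative 2:** The cuts are C7–C8 and C8–C9, C8 being inserted into a five-membered ring. A dihalocarbene adds to the C7=C9 alkene of the Hajos–Parrish-type trans-hydrindene A6, and silver-assisted opening of the dibromocyclopropane with capture of water at C7 gives A5.
- Merits: the absolute configuration comes from a proline-catalysed annulation and is secure. The ring expansion is a known reaction type and delivers the C7 hydroxyl and a C8 bromide for the methyl in one step. A5 also has the C6 and C7 oxygens already differentiated, which the chosen plan needs three steps to achieve. In these respects this road is better.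
- Weak points: reaching A6 is long, since the trans ring fusion is the disfavoured one in this ketone family and the gem-dimethyl group, the C6 oxygen and the C9 chain must all be installed first. The carbene must add to an alkene flanked by quaternary C10. The site and face of water capture rest on conformational arguments, a full equivalent of AgClO4 is consumed, and a hindered vinyl bromide must then be methylated and the alkyne turned into the Z allylic alcohol.
- Comparison: the chosen plan has the less certain key step but a convergent assembly and no trans-hydrindane problem.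

**Alternative 3:** The cuts are C7–C8 and C9–C10. The silyloxydiene A8 and the ynal A9 combine under a chiral oxazaborolidinium Lewis acid to give the cyclohexadiene A7, closing ring B and setting C10.
- Merits: it is the most convergent of all. Ring A is bought ready-made, two skeletal bonds and the stereocentre form in one step, and the enol ether stores the C6 oxygen by the same device used in the chosen plan. If the cycloaddition worked, this road would probably be the shortest.
- Weak points: the diene terminus that must become C10 is fully substituted, and the gem-dimethyl group twists the diene out of the s-cis plane, which is where dienes of this type usually fail. Face selection with an ynal at a remote, forming quaternary centre is uncertain. C7 arrives as CH2 and needs a later stereocontrolled oxidation, and the chain must be extended from the C11 aldehyde.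
- Comparison: the chosen plan makes the bond to C10 intramolecularly, with the tether held over the ring, and carries the C7 oxygen from the start. It pays for this with a longer arene synthesis.

Key step: step 16

Assumption on numbering: labdane numbering is used for all ring and chain positions, and α means the face opposite to the C10 methyl group.
Assumption on step 16: the sense of induction of the chiral ligand cannot be predicted with confidence; the ligand antipode that leads to 10R in 23 would be assigned by a first screen.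

## Route

Step 1
Reactants: 1 but-2-yn-1-ol
Product: 3 (Z)-3-iodobut-2-en-1-ol, via cyclic alkenylaluminate 2 (not isolated)
Conditions: NaAlH2(OCH2CH2OCH3)2, THF, 0 °C to rt; then I2, −78 °C to 0 °C
Reagents that add atoms: iodine, [I][I]
Why: Hydroxyl-directed trans-hydroalumination of the propargylic alcohol puts aluminium on C3 inside a five-membered aluminate, and iodinolysis with retention should give the Z vinyl iodide with iodine cis to the CH2OH group (hydroalumination–iodination).

Step 2
Reactants: 3 (Z)-3-iodobut-2-en-1-ol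
Product: 4 tert-butyl{[(2Z)-3-iodobut-2-en-1-yl]oxy}diphenylsilane
Conditions: t-BuPh2SiCl, imidazole, CH2Cl2, 0 °C to rt
Reagents that add atoms: tert-butyl(chloro)diphenylsilane, CC(C)(C)[Si](Cl)(c1ccccc1)c1ccccc1
Why: Standard silylation of a primary alcohol; the tert-butyldiphenylsilyl ether is chosen because it must outlast aqueous base, a Lewis acid and acetic acid later on.

Step 3
Reactants: 5 4-bromo-3,5-dimethylphenol; 6 1-bromo-3-methylbut-2-ene
Product: 7 2-bromo-1,3-dimethyl-5-[(3-methylbut-2-en-1-yl)oxy]benzene
Conditions: K2CO3, acetone, reflux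
Reagents that add atoms: none
Why: Williamson ether synthesis; SN2 attack of the phenoxide on the primary allylic bromide gives the O-prenyl ether needed for the sigmatropic step.

Step 4
Reactants: 7 2-bromo-1,3-dimethyl-5-[(3-methylbut-2-en-1-yl)oxy]benzene
Product: 8 4-bromo-3,5-dimethyl-2-(2-methylbut-3-en-2-yl)phenol
Conditions: N,N-diethylaniline, 185 °C, sealed tube
Reagents that add atoms: none
Why: Aromatic Claisen rearrangement: the [3,3] shift transfers the prenyl unit with allylic inversion to an ortho carbon, forming the C4–C5 bond and the quaternary benzylic carbon with its vinyl group. The two ortho positions of 7 are equivalent and the para position is blocked by bromine, so one product is expected after tautomerisation.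

Step 5
Reactants: 8 4-bromo-3,5-dimethyl-2-(2-methylbut-3-en-2-yl)phenol
Product: 9 3-bromo-6-hydroxy-2,4-dimethyl-5-(2-methylbut-3-en-2-yl)benzaldehyde
Conditions: MgCl2, Et3N, (CH2O)n, MeCN, reflux
Reagents that add atoms: paraformaldehyde (as formaldehyde), C=O
Why: Magnesium-phenoxide-directed ortho-formylation, which reacts only at the single free ortho position and is well established for ortho-tert-alkyl phenols; a second equivalent of formaldehyde takes up the hydride of the intermediate benzylic alkoxide.

Step 6
Reactants: 9 3-bromo-6-hydroxy-2,4-dimethyl-5-(2-methylbut-3-en-2-yl)benzaldehyde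
Product: 10 3-bromo-6-(methoxymethoxy)-2,4-dimethyl-5-(2-methylbut-3-en-2-yl)benzaldehyde
Conditions: NaH, CH3OCH2Cl, THF/DMF, 0 °C to rt
Reagents that add atoms: chloromethyl methyl ether, COCCl
Why: O-Alkylation of the sodium phenoxide (acetal formation); the methoxymethyl group is used on O6 because it can later be removed from the enol oxygen with a mild Lewis acid, which a methyl ether would not allow.

Step 7
Reactants: 10 3-bromo-6-(methoxymethoxy)-2,4-dimethyl-5-(2-methylbut-3-en-2-yl)benzaldehyde
Product: 12 3-bromo-6-(methoxymethoxy)-2,4-dimethyl-5-(2-methylbut-3-en-2-yl)phenol, via aryl formate 11 (not isolated)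
Conditions: mCPBA, CH2Cl2, 0 °C to rt; then K2CO3 (cat.), MeOH, rt
Reagents that add atoms: 3-chloroperoxybenzoic acid, OOC(=O)c1cccc(Cl)c1
Why: Baeyer–Villiger (Dakin-type) oxidation: the electron-rich aryl group next to an alkoxy substituent migrates in preference to hydride, and the hindered monosubstituted alkene should be epoxidised much more slowly than the aldehyde is oxidised. Methanolysis of the formate then frees the C7 phenol.

Step 8
Reactants: 12 3-bromo-6-(methoxymethoxy)-2,4-dimethyl-5-(2-methylbut-3-en-2-yl)phenol
Product: 13 [3-bromo-6-(methoxymethoxy)-2,4-dimethyl-5-(2-methylbut-3-en-2-yl)phenoxy]tri(propan-2-yl)silane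
Conditions: i-Pr3SiOTf, 2,6-lutidine, CH2Cl2, 0 °C
Reagents that add atoms: tri(propan-2-yl)silyl trifluoromethanesulfonate, CC(C)[Si](OS(=O)(=O)C(F)(F)F)(C(C)C)C(C)C
Why: Silylation of the hindered phenol with the reactive silyl triflate; the triisopropylsilyl aryl ether should survive the basic coupling steps and can later be removed from the aryl oxygen without touching the alkyl silyl ether.

Step 9
Reactants: 13 [3-bromo-6-(methoxymethoxy)-2,4-dimethyl-5-(2-methylbut-3-en-2-yl)phenoxy]tri(propan-2-yl)silane
Product: 15 2-[5-bromo-2-(methoxymethoxy)-4,6-dimethyl-3-{[tri(propan-2-yl)silyl]oxy}phenyl]-2-methylpropanal, via ozonide 14 (not isolated)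
Conditions: O3, CH2Cl2, −78 °C; then Me2S, −78 °C to rt
Reagents that add atoms: ozone, [O-][O+]=O
Why: Ozonolysis of the only C=C bond present, with reductive work-up, gives the neopentyl aldehyde; the alkene reacts far faster with ozone than the silylated arene.

Step 10
Reactants: 15 2-[5-bromo-2-(methoxymethoxy)-4,6-dimethyl-3-{[tri(propan-2-yl)silyl]oxy}phenyl]-2-methylpropanal
Product: 16 methyl (2Z)-4-[5-bromo-2-(methoxymethoxy)-4,6-dimethyl-3-{[tri(propan-2-yl)silyl]oxy}phenyl]-4-methylpent-2-enoate
Conditions: (CF3CH2O)2P(O)CH2CO2Me, KN(SiMe3)2, 18-crown-6, THF, −78 °C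
Reagents that add atoms: methyl 2-[bis(2,2,2-trifluoroethoxy)phosphoryl]acetate, COC(=O)CP(=O)(OCC(F)(F)F)OCC(F)(F)F
Why: Still–Gennari olefination: the bis(trifluoroethyl) phosphonate under dissociating conditions gives kinetic, Z-selective elimination, and hindered α-quaternary aldehydes are good substrates. This sets the cis C2=C3 geometry that later gives the anti allyl complex.

Step 11
Reactants: 16 methyl (2Z)-4-[5-bromo-2-(methoxymethoxy)-4,6-dimethyl-3-{[tri(propan-2-yl)silyl]oxy}phenyl]-4-methylpent-2-enoate
Product: 17 methyl (2Z)-4-[5-ethenyl-2-(methoxymethoxy)-4,6-dimethyl-3-{[tri(propan-2-yl)silyl]oxy}phenyl]-4-methylpent-2-enoate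
Conditions: vinylboronic acid pinacol ester, Pd(OAc)2, SPhos, K3PO4, toluene/H2O, 80 °C
Reagents that add atoms: 2-ethenyl-4,4,5,5-tetramethyl-1,3,2-dioxaborolane, C=CB1OC(C)(C)C(C)(C)O1
Why: Suzuki–Miyaura coupling; the bulky, electron-rich biaryl phosphine allows oxidative addition and reductive elimination at the aryl bromide flanked by two methyl groups, and the Z enoate and the silyl ether are expected to be inert.

Step 12
Reactants: 17 methyl (2Z)-4-[5-ethenyl-2-(methoxymethoxy)-4,6-dimethyl-3-{[tri(propan-2-yl)silyl]oxy}phenyl]-4-methylpent-2-enoate; 4 tert-butyl{[(2Z)-3-iodobut-2-en-1-yl]oxy}diphenylsilane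
Product: 19 methyl (2Z)-4-[5-[(3Z)-5-{[tert-butyl(diphenyl)silyl]oxy}-3-methylpent-3-en-1-yl]-2-(methoxymethoxy)-4,6-dimethyl-3-{[tri(propan-2-yl)silyl]oxy}phenyl]-4-methylpent-2-enoate, via alkylborane 18 (not isolated)
Conditions: 9-BBN-H, THF, 0 °C to rt; then 4, PdCl2(dppf), AsPh3, K3PO4, DMF/H2O, rt
Reagents that add atoms: none
Why: Anti-Markovnikov hydroboration of the styrene-type alkene with 9-BBN (the conjugated, hindered Z enoate is left alone), then B-alkyl Suzuki–Miyaura coupling with the vinyl iodide. The coupling proceeds with retention and carries the Z geometry of 4 into the C13=C14 bond.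

Step 13
Reactants: 19 methyl (2Z)-4-[5-[(3Z)-5-{[tert-butyl(diphenyl)silyl]oxy}-3-methylpent-3-en-1-yl]-2-(methoxymethoxy)-4,6-dimethyl-3-{[tri(propan-2-yl)silyl]oxy}phenyl]-4-methylpent-2-enoate
Product: 20 (2Z)-4-[5-[(3Z)-5-{[tert-butyl(diphenyl)silyl]oxy}-3-methylpent-3-en-1-yl]-2-(methoxymethoxy)-4,6-dimethyl-3-{[tri(propan-2-yl)silyl]oxy}phenyl]-4-methylpent-2-en-1-ol
Conditions: i-Bu2AlH, CH2Cl2, −78 °C; aqueous potassium sodium tartrate work-up
Reagents that add atoms: none
Why: 1,2-Reduction of the α,β-unsaturated ester with the aluminium hydride at low temperature gives the Z allylic alcohol without touching the double bonds or the ethers.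

Step 14
Reactants: 20 (2Z)-4-[5-[(3Z)-5-{[tert-butyl(diphenyl)silyl]oxy}-3-methylpent-3-en-1-yl]-2-(methoxymethoxy)-4,6-dimethyl-3-{[tri(propan-2-yl)silyl]oxy}phenyl]-4-methylpent-2-en-1-ol
Product: 21 (2Z)-4-[5-[(3Z)-5-{[tert-butyl(diphenyl)silyl]oxy}-3-methylpent-3-en-1-yl]-2-(methoxymethoxy)-4,6-dimethyl-3-{[tri(propan-2-yl)silyl]oxy}phenyl]-4-methylpent-2-en-1-yl methyl carbonate
Conditions: ClCO2Me, pyridine, CH2Cl2, 0 °C
Reagents that add atoms: methyl chloroformate, COC(=O)Cl
Why: Acylation of the primary alcohol; the carbonate is installed only now because every earlier palladium-catalysed step would have ionised it.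

Step 15
Reactants: 21 (2Z)-4-[5-[(3Z)-5-{[tert-butyl(diphenyl)silyl]oxy}-3-methylpent-3-en-1-yl]-2-(methoxymethoxy)-4,6-dimethyl-3-{[tri(propan-2-yl)silyl]oxy}phenyl]-4-methylpent-2-en-1-yl methyl carbonate
Product: 22 (2Z)-4-[5-[(3Z)-5-{[tert-butyl(diphenyl)silyl]oxy}-3-methylpent-3-en-1-yl]-3-hydroxy-2-(methoxymethoxy)-4,6-dimethylphenyl]-4-methylpent-2-en-1-yl methyl carbonate
Conditions: Bu4NF, AcOH, THF, 0 °C
Reagents that add atoms: none
Why: Fluoride-induced desilylation; a phenoxide is a far better leaving group from silicon than an alkoxide, so buffered fluoride at 0 °C should free the phenol selectively while the primary tert-butyldiphenylsilyl ether and the carbonate remain.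

Step 16
Reactants: 22 (2Z)-4-[5-[(3Z)-5-{[tert-butyl(diphenyl)silyl]oxy}-3-methylpent-3-en-1-yl]-3-hydroxy-2-(methoxymethoxy)-4,6-dimethylphenyl]-4-methylpent-2-en-1-yl methyl carbonate
Product: 23 (10R)-15-{[tert-butyl(diphenyl)silyl]oxy}-6-(methoxymethoxy)labda-2,5,8,13Z-tetraen-7-one (ring A with C2=C3, ring B a cross-conjugated dienone, 10β-methyl)
Conditions: Pd2(dba)3·CHCl3 (2.5 mol%), N,N'-(trans-cyclohexane-1,2-diyl)bis[2-(diphenylphosphanyl)benzamide] (7.5 mol%, using the enantiomer that gives the 10R product), toluene (0.01 M), 25 °C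
Reagents that add atoms: none
Why: Proposed new method: zerovalent palladium ionises the Z allylic carbonate with loss of CO2 and methoxide, the methoxide deprotonates the phenol, and the resulting anti allyl–palladium cation is attacked by its own phenoxide through the para carbon C10; the closest known reaction type is the palladium- or iridium-catalysed intramolecular asymmetric allylic dearomatisation of para-tethered phenols, which attacks the near allyl terminus and gives spiro dienones, whereas here the tether sits meta to the oxygen and the far terminus is attacked. Ring A closes in the six-membered endo mode, C10 bonding to the distal allyl carbon C1 so that C2=C3 ends inside the ring, because closure at the near carbon C3 would need a four-membered ring. C10 is the only new stereocentre and, as the substrate has no other, its configuration is set by the chiral bisphosphine on palladium, which must tell apart the two faces of the flat phenoxide over which the allyl unit can swing; the ligand antipode that gives 10R in 23 would be fixed in a first screen. The step needs attack by C10 and not by oxygen or by C6: an intramolecular O-alkylation would require a five-atom bridge across meta positions, intermolecular O-allylation is reversible under the catalyst and is suppressed by dilution, and C6 is ortho, carries the electron-withdrawing and bulky methoxymethoxy group and would have to become a crowded ketal-type carbon. The gem-dimethyl group at C4, buttressed by both ortho neighbours, holds the allyl unit over the ring, the Z geometry gives the anti complex directly without syn–anti isomerisation, and the allyl unit has no β-hydrogen, so diene formation cannot compete.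

Step 17
Reactants: 23 (10R)-15-{[tert-butyl(diphenyl)silyl]oxy}-6-(methoxymethoxy)labda-2,5,8,13Z-tetraen-7-one
Product: 24 (10R)-15-{[tert-butyl(diphenyl)silyl]oxy}-6-(methoxymethoxy)labda-5,8,13Z-trien-7-one
Conditions: 2-nitrobenzenesulfonohydrazide, Et3N, CH2Cl2, rt
Reagents that add atoms: none
Why: Diimide reduction: the concerted syn transfer of H2 is very sensitive to substitution, so the cis-disubstituted C2=C3 bond should react in preference to the trisubstituted C13=C14 bond and the tetrasubstituted, polarised dienone bonds.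

Step 18
Reactants: 24 (10R)-15-{[tert-butyl(diphenyl)silyl]oxy}-6-(methoxymethoxy)labda-5,8,13Z-trien-7-one
Product: 25 (10R)-15-{[tert-butyl(diphenyl)silyl]oxy}-6-hydroxylabda-5,8,13Z-trien-7-one (diosphenol)
Conditions: ZnBr2, n-PrSH, CH2Cl2, 0 °C
Reagents that add atoms: none
Why: Lewis-acid-assisted acetal cleavage: ZnBr2 chelated between the acetal oxygens and the C7 carbonyl activates the O–CH2 bond for attack by the thiol, a mild known way to remove methoxymethyl groups that leaves silyl ethers intact.

Step 19
Reactants: 25 (10R)-15-{[tert-butyl(diphenyl)silyl]oxy}-6-hydroxylabda-5,8,13Z-trien-7-one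
Product: 27 15-{[tert-butyl(diphenyl)silyl]oxy}-5α-labda-8,13Z-diene-6β,7-diol (both C7 epimers), via ketol 26 (not isolated)
Conditions: NaBH4, CeCl3·7H2O, MeOH/THF, −20 °C to rt
Reagents that add atoms: none
Why: Luche-type 1,2-reduction of the dienone at C7 (no facial bias is expected, so both C7 epimers should form) is followed by ketonisation of the enol with protonation of C5 from the α face to the more stable trans ring fusion. Reduction of the C6 ketone then occurs from the open α face, because the axial methyls on C4 and C10 close the β face, and should give the 6β-alcohol in both epimers.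

Step 20
Reactants: 27 15-{[tert-butyl(diphenyl)silyl]oxy}-5α-labda-8,13Z-diene-6β,7-diol (both C7 epimers)
Product: 28 15-{[tert-butyl(diphenyl)silyl]oxy}-6β-hydroxy-5α-labda-8,13Z-dien-7-one
Conditions: MnO2, CH2Cl2, rt
Reagents that add atoms: none
Why: Chemoselective MnO2 oxidation of the allylic C7 alcohol; the saturated, strongly hindered 6β-alcohol should not react, so both C7 epimers converge on one α-hydroxy enone, and any 7α epimer that reacts slowly is already compound 29.

Step 21
Reactants: 28 15-{[tert-butyl(diphenyl)silyl]oxy}-6β-hydroxy-5α-labda-8,13Z-dien-7-one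
Product: 29 15-{[tert-butyl(diphenyl)silyl]oxy}-5α-labda-8,13Z-diene-6β,7α-diol
Conditions: Me4NBH(OAc)3, AcOH/MeCN, −30 °C
Reagents that add atoms: none
Why: Hydroxyl-directed triacetoxyborohydride reduction: ligand exchange binds boron to the axial 6β-oxygen, and internal hydride delivery to the neighbouring C7 carbonyl occurs on the β face, which should give the 7α-alcohol and thus the trans-diaxial diol. Ketones without a neighbouring hydroxyl are not reduced by this reagent, so the external α-face pathway is suppressed.

Step 22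
Reactants: 29 15-{[tert-butyl(diphenyl)silyl]oxy}-5α-labda-8,13Z-diene-6β,7α-diol
Product: 30 15-{[tert-butyl(diphenyl)silyl]oxy}-7α-[(triethylsilyl)oxy]-5α-labda-8,13Z-dien-6β-ol
Conditions: Et3SiCl, imidazole, DMF, 0 °C
Reagents that add atoms: chlorotriethylsilane, CC[Si](Cl)(CC)CC
Why: Selective silylation: the allylic C7 hydroxyl reacts with the silyl chloride, whereas the 6β-hydroxyl, syn-axial to two methyl groups, should not under these mild conditions.

Step 23
Reactants: 30 15-{[tert-butyl(diphenyl)silyl]oxy}-7α-[(triethylsilyl)oxy]-5α-labda-8,13Z-dien-6β-ol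
Product: 31 6β-acetoxy-15-{[tert-butyl(diphenyl)silyl]oxy}-7α-[(triethylsilyl)oxy]-5α-labda-8,13Z-diene
Conditions: Ac2O, DMAP, pyridine, 50 °C
Reagents that add atoms: acetic anhydride, CC(=O)OC(C)=O
Why: DMAP-catalysed acylation of the one remaining free hydroxyl under forcing conditions; the acetylpyridinium ion is small and reactive enough for this doubly syn-axial alcohol.

Step 24
Reactants: 31 6β-acetoxy-15-{[tert-butyl(diphenyl)silyl]oxy}-7α-[(triethylsilyl)oxy]-5α-labda-8,13Z-diene
Product: 32 6β-acetoxy-5α-labda-8,13Z-diene-7α,15-diol (5S,6S,7S,10S), the target CNP0183298.2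
Conditions: Bu4NF, AcOH, THF, rt
Reagents that add atoms: none
Why: Buffered fluoride removes both silyl ethers; the trans-diaxial arrangement of O6 and O7 prevents acetyl migration to the freed C7 hydroxyl, and the hindered acetate resists solvolysis.

## Compound list

1 | but-2-yn-1-ol | CC#CCO | starting material
2 | sodium 2,2-bis(2-methoxyethoxy)-3-methyl-2,5-dihydro-1,2-oxaaluminol-2-uide (cyclic Z-alkenylaluminate) | CC1=CCO[Al-]1(OCCOC)OCCOC.[Na+] | intermediate (not isolated)
3 | (Z)-3-iodobut-2-en-1-ol | C/C(I)=C/CO | intermediate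
4 | tert-butyl{[(2Z)-3-iodobut-2-en-1-yl]oxy}diphenylsilane | C/C(I)=C/CO[Si](c1ccccc1)(c1ccccc1)C(C)(C)C | intermediate
5 | 4-bromo-3,5-dimethylphenol | Cc1cc(O)cc(C)c1Br | starting material
6 | 1-bromo-3-methylbut-2-ene | CC(C)=CCBr | starting material
7 | 2-bromo-1,3-dimethyl-5-[(3-methylbut-2-en-1-yl)oxy]benzene | CC(C)=CCOc1cc(C)c(Br)c(C)c1 | intermediate
8 | 4-bromo-3,5-dimethyl-2-(2-methylbut-3-en-2-yl)phenol | C=CC(C)(C)c1c(O)cc(C)c(Br)c1C | intermediate
9 | 3-bromo-6-hydroxy-2,4-dimethyl-5-(2-methylbut-3-en-2-yl)benzaldehyde | C=CC(C)(C)c1c(O)c(C=O)c(C)c(Br)c1C | intermediate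
10 | 3-bromo-6-(methoxymethoxy)-2,4-dimethyl-5-(2-methylbut-3-en-2-yl)benzaldehyde | C=CC(C)(C)c1c(OCOC)c(C=O)c(C)c(Br)c1C | intermediate
11 | 3-bromo-6-(methoxymethoxy)-2,4-dimethyl-5-(2-methylbut-3-en-2-yl)phenyl formate | C=CC(C)(C)c1c(OCOC)c(OC=O)c(C)c(Br)c1C | intermediate (not isolated)
12 | 3-bromo-6-(methoxymethoxy)-2,4-dimethyl-5-(2-methylbut-3-en-2-yl)phenol | C=CC(C)(C)c1c(OCOC)c(O)c(C)c(Br)c1C | intermediate
13 | [3-bromo-6-(methoxymethoxy)-2,4-dimethyl-5-(2-methylbut-3-en-2-yl)phenoxy]tri(propan-2-yl)silane | C=CC(C)(C)c1c(OCOC)c(O[Si](C(C)C)(C(C)C)C(C)C)c(C)c(Br)c1C | intermediate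
14 | 3-{2-[5-bromo-2-(methoxymethoxy)-4,6-dimethyl-3-{[tri(propan-2-yl)silyl]oxy}phenyl]propan-2-yl}-1,2,4-trioxolane | CC(C)(C2OCOO2)c1c(OCOC)c(O[Si](C(C)C)(C(C)C)C(C)C)c(C)c(Br)c1C | intermediate (not isolated)
15 | 2-[5-bromo-2-(methoxymethoxy)-4,6-dimethyl-3-{[tri(propan-2-yl)silyl]oxy}phenyl]-2-methylpropanal | CC(C)(C=O)c1c(OCOC)c(O[Si](C(C)C)(C(C)C)C(C)C)c(C)c(Br)c1C | intermediate
16 | methyl (2Z)-4-[5-bromo-2-(methoxymethoxy)-4,6-dimethyl-3-{[tri(propan-2-yl)silyl]oxy}phenyl]-4-methylpent-2-enoate | COC(=O)/C=C\C(C)(C)c1c(OCOC)c(O[Si](C(C)C)(C(C)C)C(C)C)c(C)c(Br)c1C | intermediate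
17 | methyl (2Z)-4-[5-ethenyl-2-(methoxymethoxy)-4,6-dimethyl-3-{[tri(propan-2-yl)silyl]oxy}phenyl]-4-methylpent-2-enoate | COC(=O)/C=C\C(C)(C)c1c(OCOC)c(O[Si](C(C)C)(C(C)C)C(C)C)c(C)c(C=C)c1C | intermediate
18 | methyl (2Z)-4-[5-[2-(9-borabicyclo[3.3.1]nonan-9-yl)ethyl]-2-(methoxymethoxy)-4,6-dimethyl-3-{[tri(propan-2-yl)silyl]oxy}phenyl]-4-methylpent-2-enoate | COC(=O)/C=C\C(C)(C)c1c(OCOC)c(O[Si](C(C)C)(C(C)C)C(C)C)c(C)c(CCB2C3CCCC2CCC3)c1C | intermediate (not isolated)
19 | methyl (2Z)-4-[5-[(3Z)-5-{[tert-butyl(diphenyl)silyl]oxy}-3-methylpent-3-en-1-yl]-2-(methoxymethoxy)-4,6-dimethyl-3-{[tri(propan-2-yl)silyl]oxy}phenyl]-4-methylpent-2-enoate | COC(=O)/C=C\C(C)(C)c1c(OCOC)c(O[Si](C(C)C)(C(C)C)C(C)C)c(C)c(CC/C(C)=C\CO[Si](c2ccccc2)(c2ccccc2)C(C)(C)C)c1C | intermediate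
20 | (2Z)-4-[5-[(3Z)-5-{[tert-butyl(diphenyl)silyl]oxy}-3-methylpent-3-en-1-yl]-2-(methoxymethoxy)-4,6-dimethyl-3-{[tri(propan-2-yl)silyl]oxy}phenyl]-4-methylpent-2-en-1-ol | OC/C=C\C(C)(C)c1c(OCOC)c(O[Si](C(C)C)(C(C)C)C(C)C)c(C)c(CC/C(C)=C\CO[Si](c2ccccc2)(c2ccccc2)C(C)(C)C)c1C | intermediate
21 | (2Z)-4-[5-[(3Z)-5-{[tert-butyl(diphenyl)silyl]oxy}-3-methylpent-3-en-1-yl]-2-(methoxymethoxy)-4,6-dimethyl-3-{[tri(propan-2-yl)silyl]oxy}phenyl]-4-methylpent-2-en-1-yl methyl carbonate | COC(=O)OC/C=C\C(C)(C)c1c(OCOC)c(O[Si](C(C)C)(C(C)C)C(C)C)c(C)c(CC/C(C)=C\CO[Si](c2ccccc2)(c2ccccc2)C(C)(C)C)c1C | intermediate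
22 | (2Z)-4-[5-[(3Z)-5-{[tert-butyl(diphenyl)silyl]oxy}-3-methylpent-3-en-1-yl]-3-hydroxy-2-(methoxymethoxy)-4,6-dimethylphenyl]-4-methylpent-2-en-1-yl methyl carbonate | COC(=O)OC/C=C\C(C)(C)c1c(OCOC)c(O)c(C)c(CC/C(C)=C\CO[Si](c2ccccc2)(c2ccccc2)C(C)(C)C)c1C | intermediate (key-step precursor)
23 | (10R)-15-{[tert-butyl(diphenyl)silyl]oxy}-6-(methoxymethoxy)labda-2,5,8,13Z-tetraen-7-one | COCOC1=C2C(C)(C)C=CC[C@]2(C)C(CC/C(C)=C\CO[Si](c3ccccc3)(c3ccccc3)C(C)(C)C)=C(C)C1=O | intermediate (key-step product)
24 | (10R)-15-{[tert-butyl(diphenyl)silyl]oxy}-6-(methoxymethoxy)labda-5,8,13Z-trien-7-one | COCOC1=C2C(C)(C)CCC[C@]2(C)C(CC/C(C)=C\CO[Si](c3ccccc3)(c3ccccc3)C(C)(C)C)=C(C)C1=O | intermediate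
25 | (10R)-15-{[tert-butyl(diphenyl)silyl]oxy}-6-hydroxylabda-5,8,13Z-trien-7-one | OC1=C2C(C)(C)CCC[C@]2(C)C(CC/C(C)=C\CO[Si](c3ccccc3)(c3ccccc3)C(C)(C)C)=C(C)C1=O | intermediate
26 | 15-{[tert-butyl(diphenyl)silyl]oxy}-7-hydroxy-5α-labda-8,13Z-dien-6-one (both C7 epimers) | O=C1C(O)C(C)=C(CC/C(C)=C\CO[Si](c3ccccc3)(c3ccccc3)C(C)(C)C)[C@@]2(C)CCCC(C)(C)[C@H]12 | intermediate (not isolated)
27 | 15-{[tert-butyl(diphenyl)silyl]oxy}-5α-labda-8,13Z-diene-6β,7-diol (both C7 epimers) | O[C@@H]1C(O)C(C)=C(CC/C(C)=C\CO[Si](c3ccccc3)(c3ccccc3)C(C)(C)C)[C@@]2(C)CCCC(C)(C)[C@H]12 | intermediate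
28 | 15-{[tert-butyl(diphenyl)silyl]oxy}-6β-hydroxy-5α-labda-8,13Z-dien-7-one | O[C@@H]1C(=O)C(C)=C(CC/C(C)=C\CO[Si](c3ccccc3)(c3ccccc3)C(C)(C)C)[C@@]2(C)CCCC(C)(C)[C@H]12 | intermediate
29 | 15-{[tert-butyl(diphenyl)silyl]oxy}-5α-labda-8,13Z-diene-6β,7α-diol | O[C@@H]1[C@@H](O)C(C)=C(CC/C(C)=C\CO[Si](c3ccccc3)(c3ccccc3)C(C)(C)C)[C@@]2(C)CCCC(C)(C)[C@H]12 | intermediate
30 | 15-{[tert-butyl(diphenyl)silyl]oxy}-7α-[(triethylsilyl)oxy]-5α-labda-8,13Z-dien-6β-ol | O[C@@H]1[C@@H](O[Si](CC)(CC)CC)C(C)=C(CC/C(C)=C\CO[Si](c3ccccc3)(c3ccccc3)C(C)(C)C)[C@@]2(C)CCCC(C)(C)[C@H]12 | intermediate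
31 | 6β-acetoxy-15-{[tert-butyl(diphenyl)silyl]oxy}-7α-[(triethylsilyl)oxy]-5α-labda-8,13Z-diene | CC(=O)O[C@@H]1[C@@H](O[Si](CC)(CC)CC)C(C)=C(CC/C(C)=C\CO[Si](c3ccccc3)(c3ccccc3)C(C)(C)C)[C@@]2(C)CCCC(C)(C)[C@H]12 | intermediate
32 | 6β-acetoxy-5α-labda-8,13Z-diene-7α,15-diol (5S,6S,7S,10S) | CC(=O)O[C@@H]1[C@@H](O)C(C)=C(CC/C(C)=C\CO)[C@@]2(C)CCCC(C)(C)[C@H]12 | target

## Step count and least certain steps

Total: 24 steps. Longest linear sequence: 22 steps (steps 3–24, from 4-bromo-3,5-dimethylphenol 5). Steps 1–2 make the side-chain fragment 4.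

**Step 16 (key step).** The most likely failure is attack of the phenoxide through C6 instead of C10, since both closures are six-membered and no closely related fused-ring case exists. Low discrimination between the two faces of the phenoxide by the ligand is the second risk. A slow ring closure would also let intermolecular O-allylation consume material. The fallback uses known chemistry and sets out from 19. Copper hydride conjugate reduction of the enoate ([CuH(PPh3)]6, PhSiH3) would give the saturated ester F1. Reduction with i-Bu2AlH would give the primary alcohol F2, and MsCl/Et3N the mesylate F3. Buffered Bu4NF would free the phenol to give the phenol mesylate F4. KOt-Bu in t-BuOH at high dilution would then close ring A by the classical base-mediated intramolecular alkylative dearomatisation of a phenoxide, giving the racemic dienone F5. Resolution of F5 by preparative chromatography on a chiral stationary phase would return the route at 24.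

**Step 4 (Claisen rearrangement).** The most likely failure is loss of the first-formed phenol by further thermal reactions: the abnormal Claisen pathway, ring closure of the hydroxyl onto the new alkene, or fragmentation and recombination of the prenyl unit. The hydroxyl of 8 lies next to the vinyl group and the new quaternary carbon is crowded by the neighbouring methyl. The fallback sets out from 5. Ortho-formylation first (MgCl2, Et3N, paraformaldehyde) would give 5-bromo-2-hydroxy-4,6-dimethylbenzaldehyde F6, and O-prenylation with 6 the ether 5-bromo-4,6-dimethyl-2-[(3-methylbut-2-en-1-yl)oxy]benzaldehyde F7. The sigmatropic shift of F7 has only one free ortho position and gives a phenol locked in a hydrogen bond to the aldehyde, which cannot feed the follow-up reactions. This returns the route at 9.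

**Step 17 (diimide reduction).** The most likely failure is incomplete discrimination between the ring-A alkene, slowed by the neighbouring quaternary C4, and the trisubstituted side-chain alkene, leading to over-reduction of the chain. The fallback sets out from 23 and replaces the hydrogen-transfer reagent by homogeneous hydrogenation with RhCl(PPh3)3 and H2. This catalyst selects by alkene coordination and is very slow with trisubstituted alkenes. It returns at 24 without a new compound.

**Step 21 (directed reduction).** The most likely failure is loss of internal delivery, giving external hydride attack from the α face or conjugate reduction of the enone; boron may bind poorly to the very hindered axial hydroxyl. The fallback sets out from 28. Luche reduction from the α face would give the cis-diol 15-{[tert-butyl(diphenyl)silyl]oxy}-5α-labda-8,13Z-diene-6β,7β-diol F8. Mitsunobu inversion at the allylic C7 hydroxyl (4-nitrobenzoic acid, PPh3, diisopropyl azodicarboxylate), which the 6β-hydroxyl is too hindered to join, would give the 7α-(4-nitrobenzoate) F9. Methanolysis (K2CO3, MeOH) returns the route at 29.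

**Step 23 (acetylation).** The most likely failure is no or very slow acylation, because the 6β-hydroxyl is syn-axial to two methyl groups and also flanked by the 7α-silyl ether; forcing conditions could then cause silyl loss or migration. The fallback sets out from 28, where C7 is trigonal and carries no silyl group. Acetylation (Ac2O, DMAP) would give the 6β-acetoxy enone F10. Luche reduction from the α face would give the 7β-alcohol F11. Mitsunobu inversion with 4-nitrobenzoic acid would give the 7α-(4-nitrobenzoate) F12. Brief methanolysis would cleave only the activated benzoate and give the 6β-acetoxy-7α-alcohol F13. Desilylation with Bu4NF then reaches the target 32 directly.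

## Further compounds

F1 | step 16 | methyl 4-[5-[(3Z)-5-{[tert-butyl(diphenyl)silyl]oxy}-3-methylpent-3-en-1-yl]-2-(methoxymethoxy)-4,6-dimethyl-3-{[tri(propan-2-yl)silyl]oxy}phenyl]-4-methylpentanoate | COC(=O)CCC(C)(C)c1c(OCOC)c(O[Si](C(C)C)(C(C)C)C(C)C)c(C)c(CC/C(C)=C\CO[Si](c2ccccc2)(c2ccccc2)C(C)(C)C)c1C
F2 | step 16 | 4-[5-[(3Z)-5-{[tert-butyl(diphenyl)silyl]oxy}-3-methylpent-3-en-1-yl]-2-(methoxymethoxy)-4,6-dimethyl-3-{[tri(propan-2-yl)silyl]oxy}phenyl]-4-methylpentan-1-ol | OCCCC(C)(C)c1c(OCOC)c(O[Si](C(C)C)(C(C)C)C(C)C)c(C)c(CC/C(C)=C\CO[Si](c2ccccc2)(c2ccccc2)C(C)(C)C)c1C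
F3 | step 16 | 4-[5-[(3Z)-5-{[tert-butyl(diphenyl)silyl]oxy}-3-methylpent-3-en-1-yl]-2-(methoxymethoxy)-4,6-dimethyl-3-{[tri(propan-2-yl)silyl]oxy}phenyl]-4-methylpentyl methanesulfonate | CS(=O)(=O)OCCCC(C)(C)c1c(OCOC)c(O[Si](C(C)C)(C(C)C)C(C)C)c(C)c(CC/C(C)=C\CO[Si](c2ccccc2)(c2ccccc2)C(C)(C)C)c1C
F4 | step 16 | 4-[5-[(3Z)-5-{[tert-butyl(diphenyl)silyl]oxy}-3-methylpent-3-en-1-yl]-3-hydroxy-2-(methoxymethoxy)-4,6-dimethylphenyl]-4-methylpentyl methanesulfonate | CS(=O)(=O)OCCCC(C)(C)c1c(OCOC)c(O)c(C)c(CC/C(C)=C\CO[Si](c2ccccc2)(c2ccccc2)C(C)(C)C)c1C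
F5 | step 16 | racemic 15-{[tert-butyl(diphenyl)silyl]oxy}-6-(methoxymethoxy)labda-5,8,13Z-trien-7-one | COCOC1=C2C(C)(C)CCCC2(C)C(CC/C(C)=C\CO[Si](c3ccccc3)(c3ccccc3)C(C)(C)C)=C(C)C1=O
F6 | step 4 | 5-bromo-2-hydroxy-4,6-dimethylbenzaldehyde | O=Cc1c(O)cc(C)c(Br)c1C
F7 | step 4 | 5-bromo-4,6-dimethyl-2-[(3-methylbut-2-en-1-yl)oxy]benzaldehyde | CC(C)=CCOc1cc(C)c(Br)c(C)c1C=O
F0 | step 17 | none | none
F8 | step 21 | 15-{[tert-butyl(diphenyl)silyl]oxy}-5α-labda-8,13Z-diene-6β,7β-diol | O[C@@H]1[C@H](O)C(C)=C(CC/C(C)=C\CO[Si](c3ccccc3)(c3ccccc3)C(C)(C)C)[C@@]2(C)CCCC(C)(C)[C@H]12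
F9 | step 21 | 15-{[tert-butyl(diphenyl)silyl]oxy}-6β-hydroxy-5α-labda-8,13Z-dien-7α-yl 4-nitrobenzoate | O[C@@H]1[C@@H](OC(=O)c3ccc(cc3)[N+](=O)[O-])C(C)=C(CC/C(C)=C\CO[Si](c3ccccc3)(c3ccccc3)C(C)(C)C)[C@@]2(C)CCCC(C)(C)[C@H]12
F10 | step 23 | 6β-acetoxy-15-{[tert-butyl(diphenyl)silyl]oxy}-5α-labda-8,13Z-dien-7-one | CC(=O)O[C@@H]1C(=O)C(C)=C(CC/C(C)=C\CO[Si](c3ccccc3)(c3ccccc3)C(C)(C)C)[C@@]2(C)CCCC(C)(C)[C@H]12
F11 | step 23 | 6β-acetoxy-15-{[tert-butyl(diphenyl)silyl]oxy}-5α-labda-8,13Z-dien-7β-ol | CC(=O)O[C@@H]1[C@H](O)C(C)=C(CC/C(C)=C\CO[Si](c3ccccc3)(c3ccccc3)C(C)(C)C)[C@@]2(C)CCCC(C)(C)[C@H]12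
F12 | step 23 | 6β-acetoxy-15-{[tert-butyl(diphenyl)silyl]oxy}-5α-labda-8,13Z-dien-7α-yl 4-nitrobenzoate | CC(=O)O[C@@H]1[C@@H](OC(=O)c3ccc(cc3)[N+](=O)[O-])C(C)=C(CC/C(C)=C\CO[Si](c3ccccc3)(c3ccccc3)C(C)(C)C)[C@@]2(C)CCCC(C)(C)[C@H]12
F13 | step 23 | 6β-acetoxy-15-{[tert-butyl(diphenyl)silyl]oxy}-5α-labda-8,13Z-dien-7α-ol | CC(=O)O[C@@H]1[C@@H](O)C(C)=C(CC/C(C)=C\CO[Si](c3ccccc3)(c3ccccc3)C(C)(C)C)[C@@]2(C)CCCC(C)(C)[C@H]12
A1 | alternative 1 | 3-[4-{[tert-butyl(diphenyl)silyl]oxy}but-1-en-2-yl]-2-(1-hydroxy-3-methylbut-3-en-1-yl)-3-methylcyclohexan-1-one (configuration as in the SMILES) | C=C(C)C[C@H](O)[C@H]1C(=O)CCC[C@]1(C)C(=C)CCO[Si](c1ccccc1)(c1ccccc1)C(C)(C)C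
A2 | alternative 1 | 3-methylcyclohex-2-en-1-one | CC1=CC(=O)CCC1
A3 | alternative 1 | [4-{[tert-butyl(diphenyl)silyl]oxy}but-1-en-2-yl]bis(2-methylpropyl)alumane | C=C(CCO[Si](c1ccccc1)(c1ccccc1)C(C)(C)C)[Al](CC(C)C)CC(C)C
A4 | alternative 1 | 3-methylbut-3-enal | CC(=C)CC=O
A5 | alternative 2 | 8-bromo-6β-[(tert-butyldimethylsilyl)oxy]-7α-hydroxy decalin with C8=C9 alkene and a 4-[tri(propan-2-yl)silyl]but-3-ynyl group on C9 | CC(C)(C)[Si](C)(C)O[C@@H]1[C@@H](O)C(Br)=C(CCC#C[Si](C(C)C)(C(C)C)C(C)C)[C@@]2(C)CCCC(C)(C)[C@H]12
A6 | alternative 2 | trans-fused hydrindene with C7=C9 alkene, 6β-[(tert-butyldimethylsilyl)oxy] group and the same silylbutynyl chain on C9 | CC(C)(C)[Si](C)(C)O[C@@H]1C=C(CCC#C[Si](C(C)C)(C(C)C)C(C)C)[C@@]2(C)CCCC(C)(C)[C@H]12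
A7 | alternative 3 | bicyclic cyclohexadiene with C6 silyl enol ether, C8=C9 alkene and C11 aldehyde | CC(C)(C)[Si](C)(C)OC1=C2C(C)(C)CCC[C@]2(C)C(C=O)=C(C)C1
A8 | alternative 3 | tert-butyldimethyl{[1-(2,6,6-trimethylcyclohex-1-en-1-yl)ethenyl]oxy}silane | C=C(O[Si](C)(C)C(C)(C)C)C1=C(C)CCCC1(C)C
A9 | alternative 3 | but-2-ynal | CC#CC=O
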